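- I began with a leftover: if each target takes one coupling partner, autumn still held 66.9% of its charged coupling partner at 20.0 h, and midnight held 84.7%.

common to all: substrate 0.30 M; initiator 8.8 mol%

| flask | coupling partner | transfer agent | remark | time |
|---|---|---|---|---|
| autumn | 1.5 equiv | 0.13 M | run made earlier |  |
| midnight | 1.5 equiv | 0.31 M | run made earlier |  |
| east | 1.50 equiv | 0.0900 M |  | 20 h |
| south | 1.50 equiv | 0.270 M |  | 20 h |

| run | time / h | side product / % | target / % | first chain carrier / % | substrate / % |
|---|---|---|---|---|---|
| autumn | 1.50 | 0.5 | 3.7 | 0.8 | 95.4 |
| autumn | 4.00 | 0 | 11.1 | 0.3 | 87.7 |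
| autumn | 8.00 | 0.5 | 23.6 | 1.2 | 76.7 |
| autumn | 20.0 | 2.0 | 49.7 | 0.1 | 48.1 |
| midnight | 2.50 | 0 | 3.8 | 0 | 97.1 |
| midnight | 8.00 | 1.7 | 10.7 | 0 | 89.3 |
| midnight | 12.0 | 1.5 | 14.7 | 0.2 | 83.8 |
| midnight | 20.0 | 1.9 | 22.9 | 0.4 | 74.7 |

(each reading ± 0.5 percentage points)

1. which of these there is most of at the end, counted by the substrate in it, east (substrate / first chain carrier / target / side product)
2. which of these there is most of at the end, counted by the substrate in it, south (substrate / first chain carrier / target / side product)
3. amount of the one of these that there is most of at the end, in percent of the substrate charged, east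
4. amount of the one of these that there is most of at the end, in percent of the substrate charged, south

- the analysis behind the earlier runs scatters by 0.5 percentage points, standard deviation

- I replaced each curve by one exponential through its reading and called its mean constant k: the natural logarithm of charged over left, divided by time.
- In autumn the substrate's k read 0.0328 h⁻¹ at 4.00 h and 0.0366 h⁻¹ at 20.0 h. The coupling partner's k read 0.0192 h⁻¹ and 0.0201 h⁻¹, which the scatter allows as steady, so I treated its loss as pseudo-first-order.
- Next I multiplied the coupling partner's k by the charged transfer agent, [T]. Autumn gave 0.00262 M h⁻¹ and midnight 0.00257 M h⁻¹, so I carried their mean, G = k[T] = 0.00259 M h⁻¹.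
- For east and south, which keep autumn's charges of substrate, coupling partner and initiator, I took k = G/[T], and target as the charged coupling partner times the fraction consumed, one minus e^(−kt). My reckoning gave east 65.7% target, which leads. It gave south 26.2% target. Holding side product at midnight's 1.9% left south 71.9% substrate, which leads.
- The forecast said target at 64% in east and substrate at 71% in south, holding that “The transfer agent retards the reaction but is not used up stoichiometrically”. It reckoned from substrate constants, and my east figure stood 1.7 percentage points above its own.
- The flasks gave target at 66.5% in east and substrate at 71.9% in south.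

    initiator → 2 initiating radical (k = 9.21 × 10⁻⁵ min⁻¹)
    substrate + initiating radical → capped initiator + first chain carrier (k = 18100 L mol⁻¹ s⁻¹)
    coupling partner + first chain carrier → target + second chain carrier (k = 4.50 × 10⁵ L mol⁻¹ min⁻¹)
    substrate + second chain carrier → by-product + first chain carrier (k = 32700 L mol⁻¹ s⁻¹)
    transfer agent + first chain carrier → side product + idle radical (kL = 48300 L mol⁻¹ min⁻¹)
    2 idle radical → ended radicals (k = 7.00 × 10⁸ L mol⁻¹ s⁻¹)
    2 first chain carrier → ended chains A (k = 2.30 × 10⁸ L mol⁻¹ s⁻¹)
    2 second chain carrier → ended chains B (k = 4.00 × 10⁶ L mol⁻¹ s⁻¹)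

- East's leftover coupling partner, 56%, returns G = 0.00264 M h⁻¹. The neighbour is east with 0.12 M substrate, its equivalents and loadings kept, so its initiator charge fell by the same factor, 0.400. I scaled G by that factor, to 0.00104 M h⁻¹, which reckons 30.9% target. That neighbour gave 30.9% target and 67.2% substrate, so substrate holds most there. With those equivalents and loadings kept, target and substrate hold the same at 0.682 times east's substrate.

The readings come from a simulation from invented constants, noise included.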